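**Retrosynthetic overview**
1. The target comes from global hydrogenolysis of a doubly p-xylylene-strapped hexadeca-O-benzyl tetramer. All four pyran rings are inherited from (−)-epicatechin.
2. Key disconnection: both upper interflavan bonds, C4(unit 2)–C8(unit 3) and C4(unit 1)–C8(unit 2), are cut at once. This leads to a lower dimer carrying two strapped, C4-activated epicatechin arms. In the forward direction one Lewis-acid operation closes a 15-membered ring and then a 23-membered ring.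
3. The two-armed precursor comes from benzylated catechin-(4β→8)-epicatechin diol and two equivalents of an arm bromide by double O-alkylation.
4. The 2,3-trans-3,4-cis unit 3 comes from benzylated epicatechin-(4β→8)-epicatechin. Both 3-OH groups are oxidised to ketones and reduced face-selectively, which inverts C3 of unit 3 and restores C3 of unit 4.
5. The dimer and the arm both come from 4β-(2-ethoxyethoxy)tetra-O-benzylepicatechin, which comes from (−)-epicatechin.

**Assumption:** the SMILES decodes as (−)-epicatechin-(4β→8)-(−)-epicatechin-(4β→8)-(+)-catechin-(4β→8)-(−)-epicatechin, counted as units 1 to 4 from the top. Every unit has a 2α-aryl group; units 1, 2 and 4 carry 3α-OH, and unit 3 carries 3β-OH cis to its 4β-aryl group.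

**Step 1**
Reactants: 1 (−)-epicatechin
Product: 2 5,7,3',4'-tetra-O-benzyl-(−)-epicatechin (2α-aryl, free 3α-OH)
Conditions: BnBr (4.4 equiv), K2CO3, DMF, 0 °C to rt, Ar
Reagents that add atoms: benzyl bromide, BrCc1ccccc1
Why: Williamson etherification in which K2CO3 ionises only the four phenols, so the secondary 3-OH stays free and C2 and C3 are untouched.

**Step 2**
Reactants: 2 5,7,3',4'-tetra-O-benzyl-(−)-epicatechin
Product: 3 4β-(2-ethoxyethoxy)-5,7,3',4'-tetra-O-benzyl-(−)-epicatechin (2α-aryl, 3α-OH, 4β-OR)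
Conditions: DDQ (1.5 equiv), HOCH2CH2OEt (10 equiv), CH2Cl2, rt
Reagents that add atoms: 2-ethoxyethanol, CCOCCO
Why: DDQ benzylic C–H oxidation abstracts hydride from C4 (activated by the ortho and para oxygens of ring A), and the alcohol traps the cation from the β face, anti to the axial 3α-OH, giving a 4β-ether that serves only as a leaving group.

**Step 3**
Reactants: 3 4β-(2-ethoxyethoxy)-tetra-O-benzylepicatechin; 2 tetra-O-benzylepicatechin (3 equiv, excess recovered)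
Product: 4 octa-O-benzyl epicatechin-(4β→8)-epicatechin (both 3α-OH free)
Conditions: Me3SiOTf (0.2 equiv), CH2Cl2, −78 °C
Reagents that add atoms: none
Why: Lewis-acid SN1 Friedel–Crafts interflavan coupling in which C8 of 2 attacks the epicatechin C4 cation only from the β face, trans to the 3α-oxygen, which sets C4 of the future unit 3, while the excess of nucleophile stops growth at the dimer.

**Step 4**
Reactants: 4 octa-O-benzyl epicatechin-(4β→8)-epicatechin
Product: 5 octa-O-benzyl bis-flavan-3-one (upper unit 2α-aryl and 4β-flavanyl, lower unit 2α-aryl, both C3 = C=O)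
Conditions: Dess–Martin periodinane (3 equiv), moist CH2Cl2, rt
Reagents that add atoms: none
Why: Dess–Martin oxidation of both secondary alcohols under near-neutral conditions, known for tetra-O-benzylcatechin, leaves the benzyl ethers and the interflavan bond alone and does not enolise C2 or C4.

**Step 5**
Reactants: 5 bis-flavan-3-one
Product: 6 octa-O-benzyl catechin-(4β→8)-epicatechin (upper unit 2α-aryl, 3β-OH, 4β-aryl; lower unit 2α-aryl, 3α-OH)
Conditions: LiBH(s-Bu)3 (4 equiv), THF, −78 to −40 °C; H2O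
Reagents that add atoms: none
Why: Substrate-controlled ketone reduction by a bulky borohydride, in which hydride reaches the lower ketone from the β face opposite the 2α-aryl group and restores 3α-OH (as in the known catechin-to-epicatechin oxidation–reduction sequence), whereas the β face of the upper ketone is roofed by the quasi-axial 4β-flavanyl group, so hydride enters from the α face and gives the equatorial 3β-OH that sets the 2,3-trans-3,4-cis array of unit 3.

**Step 6**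
Reactants: 3 4β-(2-ethoxyethoxy)-tetra-O-benzylepicatechin
Product: 7 3-O-[4-(bromomethyl)benzyl] ether of 3 (arm bromide; 2α-aryl, 3α-OR, 4β-OCH2CH2OEt)
Conditions: NaH (1.1 equiv), 1,4-(BrCH2)2C6H4 (5 equiv), THF–DMF, 0 °C to rt
Reagents that add atoms: 1,4-bis(bromomethyl)benzene, BrCc1ccc(CBr)cc1
Why: Williamson etherification that stops at the monoether because the dibromide is in fivefold excess, while the C4 ether is base-stable and no stereocentre is touched.

**Step 7**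
Reactants: 6 octa-O-benzyl catechin-(4β→8)-epicatechin; 7 arm bromide (2.3 equiv)
Product: 8 two-armed dimer (O3 of unit 3 and O3 of unit 4 each carry CH2–C6H4–CH2–O3 of one unit of type 3)
Conditions: NaH (3 equiv), Bu4NI (0.1 equiv), DMF, 0 to 40 °C
Reagents that add atoms: none
Why: Double Williamson etherification with iodide catalysis that needs no selectivity because both hydroxyls receive the same arm, with every other group a base-stable ether and no stereocentre involved.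

**Step 8 (key step)**
Reactants: 8 two-armed dimer
Product: 10 doubly p-xylylene-strapped hexadeca-O-benzyl tetramer (straps: O3 unit 2 to O3 unit 3; O3 unit 1 to O3 unit 4), via singly strapped trimer-stage macrocycle 9 (not isolated)
Conditions: Me3SiOTf (0.3 equiv), 4 Å MS, CH2Cl2, 8 added over 6 h (final 0.5 mM), −78 to −30 °C
Reagents that add atoms: none
Why: Proposed new method: Me3SiOTf ionises both 4β-(2-ethoxyethoxy) groups to ring-A-stabilised C4 cations that at 0.5 mM meet only nucleophiles within the same molecule, so the arm on O3 of unit 3 closes on the free C8 of unit 3 (15-membered ring, 9) and the arm on O3 of unit 4 then closes on the C8 of the new unit 2 (23-membered ring), each attack coming from the β face anti to the axial 3α-O-strap as with every epicatechin C4 cation (sets C4 of units 2 and 1 as 4β), the two straps fix the chain at exactly four units, their 6.8–7.3 Å O···O span fits bond-vector estimates of about 7.5 Å for O3(unit 2)···O3(unit 3) and 5–7 Å for O3(unit 1)···O3(unit 4) in folded rotamers, and if the arms close in the other order the strap isomer still gives 11 in step 9; the closest known reaction types are the Lewis-acid interflavan Friedel–Crafts coupling, its diester-tethered intramolecular variant and rigid-spacer (xylylene) intramolecular glycosylation.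

**Step 9**
Reactants: 10 doubly strapped hexadeca-O-benzyl tetramer
Product: 11 epicatechin-(4β→8)-epicatechin-(4β→8)-catechin-(4β→8)-epicatechin (target)
Conditions: H2 (1 atm), Pd(OH)2/C, THF–MeOH–H2O, rt
Reagents that add atoms: none
Why: Heterogeneous hydrogenolysis cleaves all twenty benzylic C–O bonds (sixteen benzyl ethers and four strap bonds) under neutral conditions that leave the acid-labile interflavan bonds and all eleven stereocentres untouched.

**Compound list**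

1 | (−)-epicatechin | Oc1cc(O)c2c(c1)O[C@H](c1ccc(O)c(O)c1)[C@H](O)C2 | starting material

2 | 5,7,3',4'-tetra-O-benzyl-(−)-epicatechin | c1c(OCc9ccccc9)cc(OCc9ccccc9)c2c1O[C@H](c8ccc(OCc9ccccc9)c(OCc9ccccc9)c8)[C@H](O)C2 | intermediate

3 | 4β-(2-ethoxyethoxy)-5,7,3',4'-tetra-O-benzyl-(−)-epicatechin | c1c(OCc9ccccc9)cc(OCc9ccccc9)c2c1O[C@H](c8ccc(OCc9ccccc9)c(OCc9ccccc9)c8)[C@H](O)[C@H]2OCCOCC | intermediate

4 | octa-O-benzyl epicatechin-(4β→8)-epicatechin | c1c(OCc9ccccc9)cc(OCc9ccccc9)c2c1O[C@H](c8ccc(OCc9ccccc9)c(OCc9ccccc9)c8)[C@H](O)[C@H]2c1c(OCc9ccccc9)cc(OCc9ccccc9)c2c1O[C@H](c8ccc(OCc9ccccc9)c(OCc9ccccc9)c8)[C@H](O)C2 | intermediate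

5 | octa-O-benzyl (4β→8)-linked bis-flavan-3-one | c1c(OCc9ccccc9)cc(OCc9ccccc9)c2c1O[C@H](c8ccc(OCc9ccccc9)c(OCc9ccccc9)c8)C(=O)[C@H]2c1c(OCc9ccccc9)cc(OCc9ccccc9)c2c1O[C@H](c8ccc(OCc9ccccc9)c(OCc9ccccc9)c8)C(=O)C2 | intermediate

6 | octa-O-benzyl catechin-(4β→8)-epicatechin | c1c(OCc9ccccc9)cc(OCc9ccccc9)c2c1O[C@H](c8ccc(OCc9ccccc9)c(OCc9ccccc9)c8)[C@@H](O)[C@H]2c1c(OCc9ccccc9)cc(OCc9ccccc9)c2c1O[C@H](c8ccc(OCc9ccccc9)c(OCc9ccccc9)c8)[C@H](O)C2 | intermediate

7 | 3-O-[4-(bromomethyl)benzyl]-4β-(2-ethoxyethoxy)-tetra-O-benzylepicatechin | c1c(OCc9ccccc9)cc(OCc9ccccc9)c2c1O[C@H](c8ccc(OCc9ccccc9)c(OCc9ccccc9)c8)[C@H](OCc3ccc(CBr)cc3)[C@H]2OCCOCC | intermediate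

8 | two-armed dimer | c1c(OCc9ccccc9)cc(OCc9ccccc9)c2c1O[C@H](c8ccc(OCc9ccccc9)c(OCc9ccccc9)c8)[C@@H](OCc3ccc(cc3)CO[C@@H]4[C@@H](OCCOCC)c5c(OCc9ccccc9)cc(OCc9ccccc9)cc5O[C@@H]4c8ccc(OCc9ccccc9)c(OCc9ccccc9)c8)[C@H]2c1c(OCc9ccccc9)cc(OCc9ccccc9)c2c1O[C@H](c8ccc(OCc9ccccc9)c(OCc9ccccc9)c8)[C@H](OCc3ccc(cc3)CO[C@@H]4[C@@H](OCCOCC)c5c(OCc9ccccc9)cc(OCc9ccccc9)cc5O[C@@H]4c8ccc(OCc9ccccc9)c(OCc9ccccc9)c8)C2 | intermediate

9 | singly strapped trimer-stage macrocycle (second arm still open) | c1c(OCc9ccccc9)cc(OCc9ccccc9)c2c1O[C@H](c8ccc(OCc9ccccc9)c(OCc9ccccc9)c8)[C@H](OCc3ccc(cc3)C6)[C@H]2c1c(OCc9ccccc9)cc(OCc9ccccc9)c2c1O[C@H](c8ccc(OCc9ccccc9)c(OCc9ccccc9)c8)[C@@H](O6)[C@H]2c1c(OCc9ccccc9)cc(OCc9ccccc9)c2c1O[C@H](c8ccc(OCc9ccccc9)c(OCc9ccccc9)c8)[C@H](OCc3ccc(cc3)CO[C@@H]4[C@@H](OCCOCC)c5c(OCc9ccccc9)cc(OCc9ccccc9)cc5O[C@@H]4c8ccc(OCc9ccccc9)c(OCc9ccccc9)c8)C2 | intermediate (not isolated)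

10 | doubly p-xylylene-strapped hexadeca-O-benzyl tetramer | c1c(OCc9ccccc9)cc(OCc9ccccc9)c2c1O[C@H](c8ccc(OCc9ccccc9)c(OCc9ccccc9)c8)[C@H](OCc3ccc(cc3)C5)[C@H]2c1c(OCc9ccccc9)cc(OCc9ccccc9)c2c1O[C@H](c8ccc(OCc9ccccc9)c(OCc9ccccc9)c8)[C@H](OCc3ccc(cc3)C6)[C@H]2c1c(OCc9ccccc9)cc(OCc9ccccc9)c2c1O[C@H](c8ccc(OCc9ccccc9)c(OCc9ccccc9)c8)[C@@H](O6)[C@H]2c1c(OCc9ccccc9)cc(OCc9ccccc9)c2c1O[C@H](c8ccc(OCc9ccccc9)c(OCc9ccccc9)c8)[C@H](O5)C2 | intermediate

11 | epicatechin-(4β→8)-epicatechin-(4β→8)-catechin-(4β→8)-epicatechin | Oc1cc(O)c2c(c1)O[C@H](c1ccc(O)c(O)c1)[C@H](O)[C@H]2c1c(O)cc(O)c2c1O[C@H](c1ccc(O)c(O)c1)[C@H](O)[C@H]2c1c(O)cc(O)c2c1O[C@H](c1ccc(O)c(O)c1)[C@@H](O)[C@H]2c1c(O)cc(O)c2c1O[C@H](c1ccc(O)c(O)c1)[C@H](O)C2 | target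

**Totals**
- Total steps: 9.
- Longest linear sequence: 8 (steps 1, 2, 3, 4, 5, 7, 8, 9).

**Steps most likely to fail**

Step 8. The second, 23-membered closure may lose to proton loss from the cation or to attack at a C6 position. The fallback gives up the straps and grows the chain intermolecularly.
- It sets out from 6, which is used in threefold excess as the nucleophile towards 3 (Me3SiOTf, CH2Cl2, −78 °C). This gives the dodeca-O-benzyl epicatechin-(4β→8)-catechin-(4β→8)-epicatechin trimer F1.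
- The trimer, again in excess, is coupled once more with 3 to give the strap-free hexadeca-O-benzyl tetramer F2.
- Hydrogenolysis over Pd(OH)2/C comes back to the route at 11.

Step 5. Hydride may fail to enter the upper ketone from the α face, or C2 and C4 may epimerise through the enolate. The fallback takes unit 3 from (+)-catechin instead of inverting C3.
- It sets out from 2 and commercial (+)-catechin.
- The catechin is benzylated to tetra-O-benzyl-(+)-catechin F3 and oxidised with DDQ and 2-ethoxyethanol to its 4β-(2-ethoxyethoxy) derivative F4.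
- This ether is coupled with excess 2 under TiCl4, which binds the free 3β-oxygen. A 4α/4β mixture is expected.
- The 3,4-cis (4β) dimer is separated by chromatography. The sequence comes back to the route at 6.

Step 7. The 3β-OH of unit 3, flanked by the 4β-flavanyl and 2α-aryl groups, may resist etherification. The fallback hangs both arms on the accessible oxygen of unit 4 through a three-armed core.
- It sets out from 3 and 6.
- Two equivalents of the sodium alkoxide of 3 react with 1,3,5-tris(bromomethyl)benzene to give the two-armed benzylic bromide F5.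
- This bromide alkylates only the 3-OH of unit 4 in 6, giving the mono-etherified two-armed dimer F6.
- Me3SiOTf at high dilution closes both arms in one operation to the mesitylene-capped macrobicyclic tetramer F7, in which the unit 3 hydroxyl is free.
- Hydrogenolysis comes back to the route at 11.

**Further compounds**

F1 | step 8 | dodeca-O-benzyl epicatechin-(4β→8)-catechin-(4β→8)-epicatechin | c1c(OCc9ccccc9)cc(OCc9ccccc9)c2c1O[C@H](c8ccc(OCc9ccccc9)c(OCc9ccccc9)c8)[C@H](O)[C@H]2c1c(OCc9ccccc9)cc(OCc9ccccc9)c2c1O[C@H](c8ccc(OCc9ccccc9)c(OCc9ccccc9)c8)[C@@H](O)[C@H]2c1c(OCc9ccccc9)cc(OCc9ccccc9)c2c1O[C@H](c8ccc(OCc9ccccc9)c(OCc9ccccc9)c8)[C@H](O)C2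

F2 | step 8 | strap-free hexadeca-O-benzyl tetramer | c1c(OCc9ccccc9)cc(OCc9ccccc9)c2c1O[C@H](c8ccc(OCc9ccccc9)c(OCc9ccccc9)c8)[C@H](O)[C@H]2c1c(OCc9ccccc9)cc(OCc9ccccc9)c2c1O[C@H](c8ccc(OCc9ccccc9)c(OCc9ccccc9)c8)[C@H](O)[C@H]2c1c(OCc9ccccc9)cc(OCc9ccccc9)c2c1O[C@H](c8ccc(OCc9ccccc9)c(OCc9ccccc9)c8)[C@@H](O)[C@H]2c1c(OCc9ccccc9)cc(OCc9ccccc9)c2c1O[C@H](c8ccc(OCc9ccccc9)c(OCc9ccccc9)c8)[C@H](O)C2

F3 | step 5 | 5,7,3',4'-tetra-O-benzyl-(+)-catechin | c1c(OCc9ccccc9)cc(OCc9ccccc9)c2c1O[C@H](c8ccc(OCc9ccccc9)c(OCc9ccccc9)c8)[C@@H](O)C2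

F4 | step 5 | 4β-(2-ethoxyethoxy)-5,7,3',4'-tetra-O-benzyl-(+)-catechin | c1c(OCc9ccccc9)cc(OCc9ccccc9)c2c1O[C@H](c8ccc(OCc9ccccc9)c(OCc9ccccc9)c8)[C@@H](O)[C@H]2OCCOCC

F5 | step 7 | 1-(bromomethyl)-3,5-bis(oxymethyl)benzene carrying two units of 3 through O3 | BrCc3cc(CO[C@@H]4[C@@H](OCCOCC)c5c(OCc9ccccc9)cc(OCc9ccccc9)cc5O[C@@H]4c8ccc(OCc9ccccc9)c(OCc9ccccc9)c8)cc(CO[C@@H]4[C@@H](OCCOCC)c5c(OCc9ccccc9)cc(OCc9ccccc9)cc5O[C@@H]4c8ccc(OCc9ccccc9)c(OCc9ccccc9)c8)c3

F6 | step 7 | 6 etherified at O3 of unit 4 with F5 (unit 3 hydroxyl free) | c1c(OCc9ccccc9)cc(OCc9ccccc9)c2c1O[C@H](c8ccc(OCc9ccccc9)c(OCc9ccccc9)c8)[C@@H](O)[C@H]2c1c(OCc9ccccc9)cc(OCc9ccccc9)c2c1O[C@H](c8ccc(OCc9ccccc9)c(OCc9ccccc9)c8)[C@H](OCc3cc(CO[C@@H]4[C@@H](OCCOCC)c5c(OCc9ccccc9)cc(OCc9ccccc9)cc5O[C@@H]4c8ccc(OCc9ccccc9)c(OCc9ccccc9)c8)cc(CO[C@@H]4[C@@H](OCCOCC)c5c(OCc9ccccc9)cc(OCc9ccccc9)cc5O[C@@H]4c8ccc(OCc9ccccc9)c(OCc9ccccc9)c8)c3)C2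

F7 | step 7 | mesitylene-capped macrobicyclic hexadeca-O-benzyl tetramer (core on O3 of units 1, 2 and 4) | c1c(OCc9ccccc9)cc(OCc9ccccc9)c2c1O[C@H](c8ccc(OCc9ccccc9)c(OCc9ccccc9)c8)[C@H](OCc3cc(C5)cc(C6)c3)[C@H]2c1c(OCc9ccccc9)cc(OCc9ccccc9)c2c1O[C@H](c8ccc(OCc9ccccc9)c(OCc9ccccc9)c8)[C@H](O5)[C@H]2c1c(OCc9ccccc9)cc(OCc9ccccc9)c2c1O[C@H](c8ccc(OCc9ccccc9)c(OCc9ccccc9)c8)[C@@H](O)[C@H]2c1c(OCc9ccccc9)cc(OCc9ccccc9)c2c1O[C@H](c8ccc(OCc9ccccc9)c(OCc9ccccc9)c8)[C@H](O6)C2
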